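The easy step comes first, so I set out the flask and ask how long its initiator lasts.

substrate 0.17 M; coupling partner 0.510 M; transfer agent 8.50 mM; initiator 1.7 mM; time 5.0 h

    initiator → 2 initiating radical (k1 = 0.030 min⁻¹)
    substrate + initiating radical → capped initiator + first chain carrier (k2 = 2.1 × 10⁵ L mol⁻¹ s⁻¹)
    coupling partner + first chain carrier → target + second chain carrier (k3 = 2.6 × 10⁵ L mol⁻¹ min⁻¹)
    substrate + second chain carrier → by-product + first chain carrier (k4 = 29000 L mol⁻¹ s⁻¹)
    transfer agent + first chain carrier → side product + idle radical (k5 = 7.8 × 10⁵ L mol⁻¹ s⁻¹)
    2 idle radical → ended radicals (k6 = 9 × 10⁷ L mol⁻¹ s⁻¹)
    2 first chain carrier → ended chains A (k7 = 7.7 × 10⁶ L mol⁻¹ s⁻¹)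
    2 second chain carrier → ended chains B (k8 = 4 × 10⁷ L mol⁻¹ s⁻¹)
    substrate ⇌ dormant form (K9 = 0.30, k9 = 0.061 min⁻¹)

- in percentages every species weighs as the substrate in it: one ended chains A counts as two
- a step written with two of one species runs at k times the square of its concentration and takes two of it each time
- what has gone from substrate into another species counts as reacted, even if it can come back
- the reaction counts as stopped when no species that holds the substrate changes by six tenths of a point or more over the second half of the time
- run time (flask): 5.0 h

* at 5.0 h, what has stopped the reaction, if anything has (the coupling partner has run out first / all of the substrate has reacted / forward and back rates have come level / it is still moving)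
* conversion of substrate at 5.0 h

In this flask the initiator has a half-life of 0.39 h by its own step, far shorter than the run of 5.0 h, and 0.0123% of it should be left at the end. So I book 3.40 mM of initiating radical, twice its charge. Each radical takes one substrate and starts a first chain carrier. That carrier either couples, pseudo-first-order in the excess coupling partner, or meets the transfer agent, which ends the chain. Coupling gives a target and a second chain carrier, which takes one more substrate and returns the first chain carrier.

I assume every chain ends at the transfer agent, so side product equals radicals booked. Let m be the coupling constant times the coupling partner charge, over the transfer constant: 2.83 mM, the level of transfer agent at which both fates are equally likely. It lies below the charge of transfer agent, so the kinetic chain length, target per radical, is 0.333, and substrate lost to target and side product comes to 4.53 mM. The balance with the dormant form relaxes in 2.62 min, short against the run, so what remains splits with dormant form over substrate equal to 0.30, which leaves 76.9% of it as substrate. I commit to 25.1%, with forward and back rates level.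

The weak link is the constant transfer agent, since the chains use 40.0% of its charge. Each side product takes one transfer agent T, and the target P rises as dP = −(m/T) dT. Integrated, this gives the target yield, the target a charge of radicals makes before its chains have ended: m times the natural logarithm of the transfer agent charged over the transfer agent remaining, 1.45 mM. This is far less than the coupling partner charged, so m holds. The conversion becomes 25.3%.

The forecast gives 25.3% and forward and back rates have come level, since “The transfer agent outcompetes the coupling partner and kills the chains”.

This flask gives 25.3% and forward and back rates have come level, and at 50.0 h the conversion still reads 25.3%. My target yield is 0.851% of the substrate charged, and the flask holds 0.850% at 5.00 h.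

In the neighbour charged with 0.043 M of substrate, m and the logarithm are unchanged, so the same 1.45 mM is now 3.37% of the charge, with conversion 31.8%. That neighbour gives 3.36% of target and 31.7%.

The rate constants stand for no real mixture; no experiment stands behind them.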